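**Late readings.** Late in the east run the target stops climbing: 48.5% at 10.0 min, 46.9% at 20.0 min. So I ask where each new flask's time falls on that curve.

| flask | substrate | partner | temperature | remark | time |
|---|---|---|---|---|---|
| north | 1.4 M | 0.73 M | 82 °C | run made earlier |  |
| east | 1.4 M | 2.9 M | 99 °C | run made earlier |  |
| north-east | 0.70 M | 1.47 M | 82 °C | run made earlier |  |
| zeta | 1.4 M | 1.47 M | 90 °C |  | 40 min |
| eta | 1.4 M | 1.47 M | 75 °C |  | 40 min |
| delta | 1.4 M | 1.47 M | 105 °C |  | 40 min |

| run | time / min | target / % |
|---|---|---|
| north | 1.50 | 1.0 |
| north | 5.00 | 4.1 |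
| north | 10.0 | 6.5 |
| north | 15.0 | 10.5 |
| north | 20.0 | 11.1 |
| north | 25.0 | 13.2 |
| north | 30.0 | 14.6 |
| east | 1.50 | 17.5 |
| east | 2.50 | 27.1 |
| east | 4.00 | 35.5 |
| east | 6.00 | 42.4 |
| east | 10.0 | 48.5 |
| east | 12.0 | 47.0 |
| east | 20.0 | 46.9 |
| north-east | 2.50 | 6.9 |
| north-east | 5.00 | 11.9 |
| north-east | 10.0 | 21.5 |
| north-east | 15.0 | 26.0 |
| north-east | 30.0 | 39.1 |

(readings scatter by 1 percentage point)

- the flask that comes out highest in amount of target, in percent of the substrate charged, or "all alike" when all lie within 1.5 percentage points (zeta / eta / delta / all alike)
- target at the end, in percent of the substrate charged, zeta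
- target at the end, in percent of the substrate charged, eta
- target at the end, in percent of the substrate charged, delta

- reactions considered so far: partner -> decomposed reagent; target -> over-reaction product; substrate + partner -> target; substrate <-> dormant form

**Time.** By hand, more time gives more target up to the stop. The east run does that: 17.5% at 1.50 min, then the flat. All three new flasks stand for 40 min.

**Partner.** By hand, I take the pace as proportional to the partner charged. That is my assumption; the forecast reads an order near 1.5. The new flasks hold 1.47 M, half the east charge, with the same substrate. So I scale east's readings by that ratio.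

**Temperature.** North and east share their substrate charge. I scale north's pace up to 5.00 min to east's partner. East's pace up to 1.50 min then exceeds it by a factor of 3.58 over 17.0 K. This is a ratio of readings, so it carries their scatter. It gives the doubling step, one rough figure for the warming that doubles the early pace of target formation: 9.24 K.

**East-minutes.** I multiply a flask's time by two raised to its temperature gap from east over the doubling step. This reduced time treats every step as warming alike, a rough assumption of mine, and estimates how far along the east curve the flask has come. Eta reaches 6.60 min, before the flat. East's nearest reading, 42.4% at 6.00 min, scales to 21.5%. Zeta reaches 20.4 min, on the flat, where scaling is rough: 23.8%. Delta reaches 62.7 min, beyond east's last reading, so I have no curve for it. I put zeta narrowly above eta.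

**The forecast.** It names eta, with 31% for zeta, 36% for eta and 16% for delta: “Heat therefore hurts yield”. On eta it differs from my 21.5%.

    partner → decomposed reagent (k = 0.0150 min⁻¹, Ea = 99.0 kJ mol⁻¹)
    target → over-reaction product (k = 0.0100 min⁻¹, Ea = 106 kJ mol⁻¹)
    substrate + partner → target, rate k3*[substrate]^0.5*[partner] (k = 0.0300 M⁻⁰·⁵ min⁻¹, Ea = 91.0 kJ mol⁻¹)
    substrate ⇌ dormant form (K = 4.80, k = 0.0780 min⁻¹, Ea = 99.0 kJ mol⁻¹, ΔH = −9.00 kJ mol⁻¹)
    (constants at 90 °C)

**The result.** Highest is zeta: zeta 31.8%, eta 24.0%, delta 14.3%. Eta compares with my 21.5%, and zeta stands above my rough 23.8%. Delta sits at 62.7 min east-minutes, and its run shows what lies there: without over-reaction of the target it would hold 51.0%, the largest single effect. Its neighbour, delta with 2.4 M of substrate, has the same east-minutes and holds 9.68% of target against 26.4% of over-reaction product.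

The data stem from a simulated flask with constants of no real substance; scatter was added.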